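The route rests on disconnecting C4–C4a of the 5,6,7-trimethoxyflavan half (unit B) rather than the fragile bis-benzylic ether. The feature exploited sits in the 5-hydroxy-6,7-dimethoxyflavan half (unit A). Phenolic O5 on ring A is peri to O4 on pyran carbon C4, a 1,3-diol-like pair able to clamp the future C4 of unit B inside a 1,3-dioxine ring. Precursor 18 is this tricyclic acetal, its acetal carbon bearing a CH2–CH(Ph)–OAr chain (Ar = 3,4,5-trimethoxyphenyl). Chelation-directed departure of O5 releases an oxocarbenium ion that the symmetric arene traps. This one operation closes the pyran ring of unit B, sets its C4 trans to C2, keeps the C4–O–C4 link and liberates the 5-OH.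

Key step: step 12

Remark on the chemistry: CIP analysis of the target gives 2S,4R (2,4-trans) for both flavan units. Flavan numbering is used for both halves. The acetal carbon of 18 is carried as a mixture of epimers because it becomes planar in step 12.

Design remark: in 18 the dioxine ring holds the C4–O4 bond of unit A close to the plane of ring A, where benzylic ionisation is stereoelectronically disfavoured. A hindered pyridine is present in steps 11 and 12 to remove any protic acid. Part of alcohol 5 is stored, and aldehyde 6 is made from it only just before step 11.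

Step 1
Reactants: 1 3,4,5-trimethoxyphenol; 2 (R)-3-chloro-1-phenylpropan-1-ol
Product: 3 (S)-5-(3-chloro-1-phenylpropoxy)-1,2,3-trimethoxybenzene
Conditions: PPh3, DIAD, THF, 0 °C → rt
Reagents that add atoms: none
Why: Mitsunobu etherification of a secondary benzylic alcohol with a phenol runs by SN2 displacement, so the purchased (R)-carbinol centre is inverted to the (S)-aryl ether that becomes C2 of both flavan units, while the primary chloride is a spectator.

Step 2
Reactants: 3 (S)-5-(3-chloro-1-phenylpropoxy)-1,2,3-trimethoxybenzene
Product: 5 (S)-3-phenyl-3-(3,4,5-trimethoxyphenoxy)propan-1-ol, via acetate 4 (not isolated)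
Conditions: CsOAc, DMF, 90 °C; then MeOH, K2CO3 (cat.), rt
Reagents that add atoms: caesium acetate, CC(=O)[O-].[Cs+]
Why: SN2 displacement of the unhindered primary chloride by acetate, followed by base-catalysed transesterification in the same flask, exchanges Cl for OH without touching the benzylic ether centre, which has neither an acidic proton nor a leaving group under these conditions.

Step 3
Reactants: 5 (S)-3-phenyl-3-(3,4,5-trimethoxyphenoxy)propan-1-ol
Product: 7 (S)-3-phenyl-3-(3,4,5-trimethoxyphenoxy)propanoic acid, via aldehyde 6 (not isolated)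
Conditions: TEMPO (cat.), PhI(OAc)2 (2.2 equiv), MeCN–H2O, rt
Reagents that add atoms: water, O
Why: The TEMPO/PhI(OAc)2 oxidation takes a primary alcohol through the aldehyde and its hydrate to the acid under nearly neutral, chlorine-free conditions, so the electron-rich ring is not halogenated and the β-aryloxy group is not eliminated.

Step 4
Reactants: 7 (S)-3-phenyl-3-(3,4,5-trimethoxyphenoxy)propanoic acid
Product: 9 (S)-5,6,7-trimethoxyflavanone, via mixed anhydride 8 (not isolated)
Conditions: (CF3CO)2O (1.5 equiv), CH2Cl2, 0 °C → rt
Reagents that add atoms: trifluoroacetic anhydride, O=C(OC(=O)C(F)(F)F)C(F)(F)F (its acyl group is carried only by 8 and is lost again on the way to 9)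
Why: Intramolecular Friedel–Crafts acylation through the mixed anhydride needs no metal Lewis acid because the attacked carbon is activated by three oxygen substituents, the two ortho sites are equivalent, and the mild acid leaves the C2 benzylic ether centre intact.

Step 5
Reactants: 9 (S)-5,6,7-trimethoxyflavanone
Product: 11 (S)-5-hydroxy-6,7-dimethoxyflavanone, via boron chelate 10 (not isolated)
Conditions: BCl3 (1.2 equiv), CH2Cl2, −78 → 0 °C; then H2O
Reagents that add atoms: boron trichloride, ClB(Cl)Cl (retained only in 10)
Why: In this chelation-directed aryl methyl ether cleavage boron bridges the C4 carbonyl and the peri 5-methoxy oxygen so that chloride removes only that methyl group, and the low temperature and near-stoichiometric charge should prevent attack on 6-OMe and the chalcone ring opening that would racemise C2.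

Step 6
Reactants: 11 (S)-5-hydroxy-6,7-dimethoxyflavanone
Product: 12 (2S,4S)-6,7-dimethoxyflavan-4,5-diol (2,4-cis)
Conditions: NaBH4, THF–MeOH, 0 °C; pH 7 buffer
Reagents that add atoms: none
Why: In the borohydride reduction of a flavanone, hydride adds pseudoaxially to the half-chair whose 2-phenyl group is equatorial, so substrate control from C2 gives the equatorial alcohol, that is the 2,4-cis (4S) diol, and the cold, short reaction limits base-induced ring opening.

Step 7
Reactants: 12 (2S,4S)-6,7-dimethoxyflavan-4,5-diol
Product: 13 (2S,4S)-5-(tert-butyldimethylsilyloxy)-6,7-dimethoxyflavan-4-ol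
Conditions: TBSCl (1.05 equiv), imidazole, DMF, 0 °C
Reagents that add atoms: tert-butyldimethylsilyl chloride, CC(C)(C)[Si](C)(C)Cl
Why: Imidazole-promoted silylation is faster at the more acidic phenol than at the hindered secondary benzylic alcohol, so one equivalent should mask O5 selectively, and doing this after the reduction avoids silyl migration to a C4 alkoxide and basic treatment of the flavanone.

Step 8
Reactants: 13 (2S,4S)-5-(tert-butyldimethylsilyloxy)-6,7-dimethoxyflavan-4-ol
Product: 14 (2S,4R)-5-(tert-butyldimethylsilyloxy)-6,7-dimethoxyflavan-4-yl 4-nitrobenzoate (2,4-trans)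
Conditions: 4-O2NC6H4CO2H, PPh3, DIAD, toluene, 0 °C → rt; rapid filtration over Et3N-deactivated silica
Reagents that add atoms: 4-nitrobenzoic acid, OC(=O)c1ccc(cc1)[N+](=O)[O-]
Why: Mitsunobu inversion in a non-polar solvent delivers the carboxylate anti to the departing oxygen, and because pseudoaxial capture is also the preferred fate of any ion pair at this electron-rich carbon, SN2 and SN1 leakage converge on the 2,4-trans (4R) ester.

Step 9
Reactants: 14 (2S,4R)-5-(tert-butyldimethylsilyloxy)-6,7-dimethoxyflavan-4-yl 4-nitrobenzoate
Product: 16 (2S,4R)-6,7-dimethoxyflavan-4,5-diol (2,4-trans), via silyl ether alcohol 15 (not isolated)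
Conditions: K2CO3 (cat.), MeOH–THF, 0 °C; then TBAF (1.1 equiv), 0 °C; pH 7 buffer
Reagents that add atoms: none
Why: Base-catalysed methanolysis removes the activated benzoate first, so no free phenoxide ever faces a C4 leaving group, and fluoride desilylation then frees O5 (and clears any silyl group that has shifted to O4), neither operation breaking the C4–O bond, so 4R is kept.

Step 10
Reactants: 5 (S)-3-phenyl-3-(3,4,5-trimethoxyphenoxy)propan-1-ol
Product: 6 (S)-3-phenyl-3-(3,4,5-trimethoxyphenoxy)propanal
Conditions: Dess–Martin periodinane, CH2Cl2, 0 °C → rt; used at once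
Reagents that add atoms: none
Why: The Dess–Martin oxidation stops at the aldehyde under non-basic conditions, which matters because base would expel the phenol from this β-aryloxy aldehyde by E1cB elimination.

Step 11
Reactants: 16 (2S,4R)-6,7-dimethoxyflavan-4,5-diol; 6 (S)-3-phenyl-3-(3,4,5-trimethoxyphenoxy)propanal
Product: 18 O4,O5-cyclic acetal of 16 with 6 (both epimers at the acetal carbon), via bis-TMS ether 17 (not isolated)
Conditions: MSTFA (2.5 equiv), CH2Cl2, 0 °C → rt; then 6 (1.2 equiv), TMSOTf (5 mol%), 2,6-di-tert-butyl-4-methylpyridine (10 mol%), −78 °C; Et3N quench at −78 °C; Et3N-deactivated silica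
Reagents that add atoms: N-methyl-N-(trimethylsilyl)trifluoroacetamide, CN(C(=O)C(F)(F)F)[Si](C)(C)C (its silyl groups are carried only by 17)
Why: In this Noyori-type acetalisation the silyl amide turns both hydroxyl groups into TMS ethers under neutral conditions and catalytic TMSOTf condenses them with the aldehyde at −78 °C with loss of hexamethyldisiloxane, without water or Brønsted acid, so the C4–O4 bond is never broken and 4R is retained, while the new acetal centre needs no control because step 12 planarises it.

Step 12
Reactants: 18 O4,O5-cyclic acetal of 16 with 6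
Product: 20 beilschmieflavonoid B, via oxocarbenium ion 19 (not isolated)
Conditions: TiCl4 (1.5 equiv), 2,6-di-tert-butyl-4-methylpyridine (2 equiv), CH2Cl2 (0.005 M), −78 °C; quench at −78 °C with sat. aq. NaHCO3
Reagents that add atoms: none
Why: Titanium binds O5 and the adjacent 6-methoxy oxygen as a five-membered chelate, so the acetal carbon–O5 bond breaks (aryloxide is the better leaving group and alkyl oxygen O4 the better donor) to give 19, whereas the C4–O4 bond of unit A, tied near the plane of ring A, overlaps poorly with the π system and should not ionise first. The closest known reaction type is the Lewis-acid opening of a cyclic acetal with intramolecular Friedel–Crafts capture of the oxocarbenium ion, a relative of the oxa-Pictet–Spengler cyclisation. The pyran ring of unit B closes 6-exo-trig at the C=O+ carbon (the arene double bond lies inside the new ring) through a chair with the C2 phenyl group equatorial. The new C4 centre is controlled by the existing (S)-C2 centre together with peri strain against the flanking methoxy group that becomes 5-OMe, which pushes the bulky O4 substituent pseudoaxial and gives the 2,4-trans (4R) ether, also the more stable epimer. No site selectivity is needed on the arene because the two positions ortho to the ether oxygen are equivalent, and two ortho and one para oxygen donors make closure faster than loss of the aldehyde from 19. The hindered pyridine takes the proton released on rearomatisation so that the acid-labile bis-benzylic ether survives, and the cold bicarbonate quench frees the 5-OH.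

Compound list
1 | 3,4,5-trimethoxyphenol | COc1cc(O)cc(OC)c1OC | starting material
2 | (R)-3-chloro-1-phenylpropan-1-ol | ClCC[C@H](c1ccccc1)O | starting material
3 | (S)-5-(3-chloro-1-phenylpropoxy)-1,2,3-trimethoxybenzene | ClCC[C@@H](c1ccccc1)Oc1cc(OC)c(OC)c(OC)c1 | intermediate
4 | (S)-3-phenyl-3-(3,4,5-trimethoxyphenoxy)propyl acetate | CC(=O)OCC[C@@H](c1ccccc1)Oc1cc(OC)c(OC)c(OC)c1 | intermediate
5 | (S)-3-phenyl-3-(3,4,5-trimethoxyphenoxy)propan-1-ol | OCC[C@@H](c1ccccc1)Oc1cc(OC)c(OC)c(OC)c1 | intermediate
6 | (S)-3-phenyl-3-(3,4,5-trimethoxyphenoxy)propanal | O=CC[C@@H](c1ccccc1)Oc1cc(OC)c(OC)c(OC)c1 | intermediate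
7 | (S)-3-phenyl-3-(3,4,5-trimethoxyphenoxy)propanoic acid | OC(=O)C[C@@H](c1ccccc1)Oc1cc(OC)c(OC)c(OC)c1 | intermediate
8 | mixed anhydride of 7 with trifluoroacetic acid | FC(F)(F)C(=O)OC(=O)C[C@@H](c1ccccc1)Oc1cc(OC)c(OC)c(OC)c1 | intermediate
9 | (S)-5,6,7-trimethoxyflavanone | COc1cc2c(c(OC)c1OC)C(=O)C[C@@H](c1ccccc1)O2 | intermediate
10 | O5-dichloroboryl chelate of (S)-5-hydroxy-6,7-dimethoxyflavanone | COc1cc2c(c(OB(Cl)Cl)c1OC)C(=O)C[C@@H](c1ccccc1)O2 | intermediate
11 | (S)-5-hydroxy-6,7-dimethoxyflavanone | COc1cc2c(c(O)c1OC)C(=O)C[C@@H](c1ccccc1)O2 | intermediate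
12 | (2S,4S)-6,7-dimethoxyflavan-4,5-diol (cis) | COc1cc2c(c(O)c1OC)[C@@H](O)C[C@@H](c1ccccc1)O2 | intermediate
13 | (2S,4S)-5-(tert-butyldimethylsilyloxy)-6,7-dimethoxyflavan-4-ol | COc1cc2c(c(O[Si](C)(C)C(C)(C)C)c1OC)[C@@H](O)C[C@@H](c1ccccc1)O2 | intermediate
14 | (2S,4R)-5-(tert-butyldimethylsilyloxy)-6,7-dimethoxyflavan-4-yl 4-nitrobenzoate | COc1cc2c(c(O[Si](C)(C)C(C)(C)C)c1OC)[C@H](OC(=O)c1ccc(cc1)[N+](=O)[O-])C[C@@H](c1ccccc1)O2 | intermediate
15 | (2S,4R)-5-(tert-butyldimethylsilyloxy)-6,7-dimethoxyflavan-4-ol | COc1cc2c(c(O[Si](C)(C)C(C)(C)C)c1OC)[C@H](O)C[C@@H](c1ccccc1)O2 | intermediate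
16 | (2S,4R)-6,7-dimethoxyflavan-4,5-diol (trans) | COc1cc2c(c(O)c1OC)[C@H](O)C[C@@H](c1ccccc1)O2 | intermediate
17 | (2S,4R)-6,7-dimethoxy-4,5-bis(trimethylsilyloxy)flavan | COc1cc2c(c(O[Si](C)(C)C)c1OC)[C@H](O[Si](C)(C)C)C[C@@H](c1ccccc1)O2 | intermediate
18 | O4,O5-cyclic acetal of 16 with 6 (1,3-dioxine ring through O4, C4, C4a, C5, O5 and the acetal carbon; both acetal epimers) | O1[C@@H]2C[C@@H](c3ccccc3)Oc3cc(OC)c(OC)c(OC1C[C@@H](c4ccccc4)Oc4cc(OC)c(OC)c(OC)c4)c32 | intermediate
19 | ring-opened oxocarbenium ion, O4 doubly bonded to the former acetal carbon, O5 a titanium-bound phenolate (drawn metal-free as the zwitterion) | COc1cc2c(c([O-])c1OC)[C@H]([O+]=CC[C@@H](c1ccccc1)Oc1cc(OC)c(OC)c(OC)c1)C[C@@H](c1ccccc1)O2 | intermediate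
20 | beilschmieflavonoid B, (2S,4R)-5-hydroxy-6,7-dimethoxyflavan-4-yl (2S,4R)-5,6,7-trimethoxyflavan-4-yl ether | COc1cc2c(c(O)c1OC)[C@H](O[C@@H]1C[C@@H](c3ccccc3)Oc3cc(OC)c(OC)c(OC)c31)C[C@@H](c1ccccc1)O2 | target

Total step count: 12. Longest linear sequence: 11 (steps 1–9, 11 and 12; step 10 is a one-step branch from 5).

Steps most likely to fail

Step 12.
- **What may go wrong:** the opened ion may shed the aldehyde in a stepwise retro-hetero-Diels–Alder sense. The acetal may open at the wrong oxygen. C4 of unit A may ionise once it is released from the ring. The new ether may be lost by elimination under residual acid.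
- **Fallback:** the same cation is generated without the tether from a far better leaving group. The fallback sets out from 13 and 7 and returns at 20.
- **Path:** Mitsunobu esterification of 13 with 7 (PPh3, DIAD, toluene) inverts C4 and should give the (2S,4R)-flavan-4-yl (S)-3-phenyl-3-(3,4,5-trimethoxyphenoxy)propanoate F1. Reductive acetylation of this ester (DIBAL-H, −78 °C, then Ac2O, pyridine, DMAP) gives the α-acetoxy ether F2. BF3·OEt2 with the hindered pyridine at −78 °C ionises only the acetate, and Friedel–Crafts closure gives the 5-O-TBS ether of the target F3. TBAF buffered with acetic acid then releases 20.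

Step 11.
- **What may go wrong:** silyl triflate may ionise or epimerise C4 of unit A before the ring is closed. The aldehyde may lose its aryloxide by β-elimination. The pendant arene may capture the intermediate cation prematurely.
- **Fallback:** the acetal is built entirely without acid. The fallback sets out from 16 and returns at 18.
- **Path:** DMAP-catalysed double oxa-Michael addition of 16 to 1-phenylprop-2-yn-1-one (CH2Cl2, rt) should give the phenacyl-substituted cyclic acetal F4. Corey–Bakshi–Shibata reduction with the (S)-oxazaborolidine and BH3·SMe2 gives the (R)-carbinol F5. Mitsunobu etherification with 1 inverts this centre to the (S)-aryl ether, which is 18.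

Step 8.
- **What may go wrong:** the crowded, very electron-rich carbinol may dehydrate by an E1 path. The activated ester may re-ionise during handling, with loss of material and of stereochemical fidelity.
- **Fallback:** a deliberate SN1 exchange under stereoelectronic and thermodynamic control. The fallback sets out from 13 and returns at 15.
- **Path:** stirring 13 in acetic acid–CH2Cl2 buffered with NaOAc lets the C4 cation form reversibly. It is captured pseudoaxially, and peri strain with the 5-silyloxy group makes the trans isomer also the more stable one, so the product should be the (2S,4R)-4-acetate F6. This acetate enters the methanolysis of step 9 in place of 14 and gives 15.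

Further compounds
F1 | step 12 | (2S,4R)-5-(tert-butyldimethylsilyloxy)-6,7-dimethoxyflavan-4-yl (S)-3-phenyl-3-(3,4,5-trimethoxyphenoxy)propanoate | COc1cc2c(c(O[Si](C)(C)C(C)(C)C)c1OC)[C@H](OC(=O)C[C@@H](c1ccccc1)Oc1cc(OC)c(OC)c(OC)c1)C[C@@H](c1ccccc1)O2
F2 | step 12 | α-acetoxy ether from reductive acetylation of F1 (both epimers at the acetal carbon) | COc1cc2c(c(O[Si](C)(C)C(C)(C)C)c1OC)[C@H](OC(OC(C)=O)C[C@@H](c1ccccc1)Oc1cc(OC)c(OC)c(OC)c1)C[C@@H](c1ccccc1)O2
F3 | step 12 | 5-O-TBS ether of beilschmieflavonoid B | COc1cc2c(c(O[Si](C)(C)C(C)(C)C)c1OC)[C@H](O[C@@H]1C[C@@H](c3ccccc3)Oc3cc(OC)c(OC)c(OC)c31)C[C@@H](c1ccccc1)O2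
F4 | step 11 | O4,O5-cyclic acetal of 16 bearing a phenacyl group on the acetal carbon | O1[C@@H]2C[C@@H](c3ccccc3)Oc3cc(OC)c(OC)c(OC1CC(=O)c4ccccc4)c32
F5 | step 11 | O4,O5-cyclic acetal of 16 bearing an (R)-2-hydroxy-2-phenylethyl group on the acetal carbon | O1[C@@H]2C[C@@H](c3ccccc3)Oc3cc(OC)c(OC)c(OC1C[C@H](c4ccccc4)O)c32
F6 | step 8 | (2S,4R)-5-(tert-butyldimethylsilyloxy)-6,7-dimethoxyflavan-4-yl acetate | COc1cc2c(c(O[Si](C)(C)C(C)(C)C)c1OC)[C@H](OC(C)=O)C[C@@H](c1ccccc1)O2
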